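**Plan**
- Cuts (carotenoid numbering): C11=C12 and C11′=C12′ by Wittig reactions give a C15 ring phosphonium salt, the C10 trienedial and farnesyl; C7=C8 by Horner–Wadsworth–Emmons leads back to (R)-α-cyclocitral; the ring is cut at C1–C6 and C2–C3.
- Enabling feature: the only ring is a cyclohexene whose double bond C4=C5 lies opposite the C1–C2 bond, with the quaternary C1 beside the stereogenic C6. This is a Diels–Alder retron: diene C3=C4–C5(CH3)=C6–C7 plus an isobutene equivalent C1=C2.
- Helpers: a silyloxy group on C4 fixes the regiochemistry and is later taken out via the enol triflate; methacrolein serves as activated isobutene and its formyl group on C1 later becomes the second methyl group.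
- Forward order: diene (2 steps), ring by catalytic asymmetric [4+2], removal of both helpers, C7 aldehyde, C15 salt; farnesyl salt plus trienedial gives the C25 aldehyde; a last Wittig reaction joins C25 and C15.
- Stereochemistry: C6 is set in the cycloaddition (catalyst-controlled dienophile face plus endo approach to the E diene terminus); the polyene geometry comes from E-selective olefinations and final equilibration.

Key step: step 3

Remark: the sense of induction in step 3 is taken from the accepted formyl C–H···O binding model for 2-substituted acroleins on protonated oxazaborolidines; compounds 1, 2, 5, 13, 18 and 20 are taken as commercial (13 mainly as the 2E isomer).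

**Step 1**
Reactants: 1 {[tert-butyl(dimethyl)silyl]oxy}acetaldehyde; 2 3-(triphenyl-λ5-phosphanylidene)butan-2-one
Product: 3 (3E)-5-{[tert-butyl(dimethyl)silyl]oxy}-3-methylpent-3-en-2-one
Conditions: toluene, 80 °C
Reagents that add atoms: none
Why: Wittig olefination with a stabilised α-methyl keto-ylide should give the trisubstituted enone with the CH2O group trans to the acetyl group (E), the geometry that later places this group on the outside of the s-cis diene.

**Step 2**
Reactants: 3 (3E)-5-{[tert-butyl(dimethyl)silyl]oxy}-3-methylpent-3-en-2-one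
Product: 4 tert-butyl(dimethyl){[(2E)-3-methyl-4-{[tri(propan-2-yl)silyl]oxy}penta-2,4-dien-1-yl]oxy}silane
Conditions: TIPSOTf, Et3N, CH2Cl2, 0 °C to rt
Reagents that add atoms: triisopropylsilyl trifluoromethanesulfonate (TIPSOTf), CC(C)[Si](OS(=O)(=O)C(F)(F)F)(C(C)C)C(C)C
Why: Soft enolisation of the methyl ketone at its CH3 group (silyl enol ether formation with silyl triflate and tertiary amine) should give the cross-conjugated 2-silyloxy-1,3-diene, and the bulky triisopropylsilyl group makes it robust toward the acidic catalyst of step 3.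

**Step 3**
Reactants: 4 tert-butyl(dimethyl){[(2E)-3-methyl-4-{[tri(propan-2-yl)silyl]oxy}penta-2,4-dien-1-yl]oxy}silane; 5 2-methylprop-2-enal (methacrolein)
Product: 6 (1R,2S)-2-({[tert-butyl(dimethyl)silyl]oxy}methyl)-1,3-dimethyl-4-{[tri(propan-2-yl)silyl]oxy}cyclohex-3-ene-1-carbaldehyde
Conditions: 5 (2 equiv), (R)-3,3-diphenyl-1-(o-tolyl)tetrahydro-1H,3H-pyrrolo[1,2-c][1,3,2]oxazaborole (20 mol%) + Tf2NH (17 mol%), CH2Cl2, −78 °C; Et3N quench; chromatography
Reagents that add atoms: none
Why: The protonated oxazaborolidine binds methacrolein at boron as the s-trans enal with a formyl C–H···O contact, one aryl group screens one face, and the electron-rich 2-silyloxydiene adds to the open face in a concerted but asynchronous normal-demand Diels–Alder reaction in which the diene CH2 terminus leads onto the enal CH2. The closest known reaction type is the oxazaborolidinium-catalysed Diels–Alder reaction of 2-methacrolein with 2-silyloxy-1,3-dienes, including 1-substituted 3-silyloxydienes. The cyclohexene is closed by intermolecular [4π+2π] cycloaddition, suprafacial on both partners, so that the two new σ bonds (diene CH2 to enal CH2, diene CH terminus to the enal α-carbon) form on one face of each component. The quaternary carbon (1R) is fixed by catalyst-controlled addition to the Si face of the α-carbon (the face on which CHO, CH2 and CH3 run anticlockwise), and the ring CH centre (2S) follows from the endo position of the formyl group under the diene together with the E geometry of the substituted diene terminus, which places CHO and CH2OTBS cis. Regioselectivity is needed and is secured by the silyloxy group on the carbon next to the diene CH2 terminus, which makes that terminus the nucleophilic end and overrides the opposing methyl group, so that the quaternary carbon ends up beside the CH(CH2OTBS) carbon. Endo selectivity is needed as well, because the exo adduct would give the enantiomeric ring once the formyl group has become the second methyl group, and the minor diastereomer is therefore removed by chromatography at this stage.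

**Step 4**
Reactants: 6 (1R,2S)-2-({[tert-butyl(dimethyl)silyl]oxy}methyl)-1,3-dimethyl-4-{[tri(propan-2-yl)silyl]oxy}cyclohex-3-ene-1-carbaldehyde
Product: 8 (3S,4R)-3-({[tert-butyl(dimethyl)silyl]oxy}methyl)-4-formyl-2,4-dimethylcyclohex-1-en-1-yl trifluoromethanesulfonate, via cesium enolate 7 (not isolated)
Conditions: CsF (dried), PhNTf2, DME, rt
Reagents that add atoms: N-phenylbis(trifluoromethanesulfonimide) (PhNTf2), O=S(=O)(N(c1ccccc1)S(=O)(=O)C(F)(F)F)C(F)(F)F
Why: Fluoride cleaves the silyl enol ether far faster than the alkyl silyl ether, and O-sulfonylation of the regiodefined cesium enolate (enol triflate formation) locks the double bond between the oxygen-bearing carbon and the methyl-bearing carbon, while the neopentyl, non-enolisable aldehyde should not interfere.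

**Step 5**
Reactants: 8 (3S,4R)-3-({[tert-butyl(dimethyl)silyl]oxy}methyl)-4-formyl-2,4-dimethylcyclohex-1-en-1-yl trifluoromethanesulfonate
Product: 9 (1R,2S)-2-({[tert-butyl(dimethyl)silyl]oxy}methyl)-1,3-dimethylcyclohex-3-ene-1-carbaldehyde
Conditions: Pd(OAc)2 (5 mol%), PPh3 (10 mol%), HCO2H, Bu3N, DMF, 60 °C
Reagents that add atoms: none
Why: Palladium-catalysed formate reduction of an enol triflate (oxidative addition to zerovalent palladium, formate exchange, loss of CO2, C–H reductive elimination) should replace OTf by H without moving the double bond, which leaves the trisubstituted ring alkene of the target, and aldehyde and silyl ether are inert.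

**Step 6**
Reactants: 9 (1R,2S)-2-({[tert-butyl(dimethyl)silyl]oxy}methyl)-1,3-dimethylcyclohex-3-ene-1-carbaldehyde
Product: 11 [(1R)-2,6,6-trimethylcyclohex-2-en-1-yl]methanol ((R)-α-cyclogeraniol), via hydrazone 10 (not isolated)
Conditions: N2H4·H2O, KOH, diethylene glycol, 130 °C then 200 °C
Reagents that add atoms: none
Why: Wolff–Kishner reduction (Huang–Minlon procedure) turns the hindered, non-enolisable formyl group into the second methyl group, which makes the quaternary carbon non-stereogenic, and the hot KOH/glycol medium should also cleave the primary silyl ether so that the alcohol is obtained directly, the remaining stereocentre carrying no acidic hydrogen.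

**Step 7**
Reactants: 11 [(1R)-2,6,6-trimethylcyclohex-2-en-1-yl]methanol
Product: 12 (1R)-2,6,6-trimethylcyclohex-2-ene-1-carbaldehyde ((R)-α-cyclocitral)
Conditions: Dess–Martin periodinane, NaHCO3, CH2Cl2, 0 °C; used at once
Reagents that add atoms: none
Why: Dess–Martin oxidation under buffered, non-basic conditions should give the aldehyde without epimerisation of the α-stereocentre or migration of the ring double bond into conjugation.

**Step 8**
Reactants: 12 (1R)-2,6,6-trimethylcyclohex-2-ene-1-carbaldehyde; 13 ethyl (2E)-4-(diethoxyphosphoryl)-3-methylbut-2-enoate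
Product: 15 ethyl (2E,4E)-3-methyl-5-[(1R)-2,6,6-trimethylcyclohex-2-en-1-yl]penta-2,4-dienoate, via lithiated phosphonate 14 (not isolated)
Conditions: 13 (1.2 equiv), LiN(SiMe3)2 (1.15 equiv), THF, −78 °C; then 12, −78 °C to rt; chromatography
Reagents that add atoms: none
Why: Horner–Wadsworth–Emmons olefination with the preformed lithium phosphonate (no excess base) should give the E-disubstituted double bond and keep the 2E geometry of the reagent, addition to the carbonyl group being faster than deprotonation of the hindered α-CH.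

**Step 9**
Reactants: 15 ethyl (2E,4E)-3-methyl-5-[(1R)-2,6,6-trimethylcyclohex-2-en-1-yl]penta-2,4-dienoate
Product: 16 (2E,4E)-3-methyl-5-[(1R)-2,6,6-trimethylcyclohex-2-en-1-yl]penta-2,4-dien-1-ol
Conditions: iBu2AlH (2.3 equiv), CH2Cl2, −78 °C; aqueous potassium sodium tartrate
Reagents that add atoms: none
Why: 1,2-Reduction of the dienoate with iBu2AlH (ester to primary allylic alcohol) leaves the diene geometry and the doubly allylic stereocentre untouched.

**Step 10**
Reactants: 16 (2E,4E)-3-methyl-5-[(1R)-2,6,6-trimethylcyclohex-2-en-1-yl]penta-2,4-dien-1-ol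
Product: 17 [(2E,4E)-3-methyl-5-[(1R)-2,6,6-trimethylcyclohex-2-en-1-yl]penta-2,4-dien-1-yl](triphenyl)phosphonium bromide
Conditions: Ph3P·HBr, MeOH, rt; crystallisation
Reagents that add atoms: triphenylphosphine hydrobromide, [Br-].[PH+](c1ccccc1)(c1ccccc1)c1ccccc1
Why: Acid-mediated substitution of the allylic alcohol by PPh3 (ionisation to the delocalised pentadienyl cation and capture at the primary terminus) is the standard entry to polyenyl phosphonium salts and should give the E,E salt.

**Step 11**
Reactants: 18 (2E,6E)-1-bromo-3,7,11-trimethyldodeca-2,6,10-triene (farnesyl bromide)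
Product: 19 triphenyl[(2E,6E)-3,7,11-trimethyldodeca-2,6,10-trien-1-yl]phosphonium bromide
Conditions: PPh3, toluene, rt, dark
Reagents that add atoms: triphenylphosphine, c1ccccc1P(c1ccccc1)c1ccccc1
Why: SN2 quaternisation of PPh3 by the primary allylic bromide at room temperature should proceed without allylic transposition or loss of the E geometry.

**Step 12**
Reactants: 19 triphenyl[(2E,6E)-3,7,11-trimethyldodeca-2,6,10-trien-1-yl]phosphonium bromide; 20 (2E,4E,6E)-2,7-dimethylocta-2,4,6-trienedial
Product: 23 (2E,4E,6E,8E,10E,14E)-2,7,11,15,19-pentamethylicosa-2,4,6,8,10,14,18-heptaenal, via farnesyl ylide 21 (not isolated), via (8Z)-aldehyde 22 (not isolated)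
Conditions: n-BuLi, THF, −78 °C; added to 20 (3 equiv), THF, −78 to 0 °C; then I2 (cat.), hexane, rt, daylight; chromatography
Reagents that add atoms: none
Why: Wittig olefination of the allylic ylide with an excess of the symmetrical dialdehyde under inverse addition should favour mono-condensation, and iodine-catalysed equilibration converts the Z isomer at the new double bond into the all-E polyenal.

**Step 13**
Reactants: 17 [(2E,4E)-3-methyl-5-[(1R)-2,6,6-trimethylcyclohex-2-en-1-yl]penta-2,4-dien-1-yl](triphenyl)phosphonium bromide; 23 (2E,4E,6E,8E,10E,14E)-2,7,11,15,19-pentamethylicosa-2,4,6,8,10,14,18-heptaenal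
Product: 26 α-zeacarotene, (6R)-7′,8′-dihydro-ε,ψ-carotene, via C15 ylide 24 (not isolated), via (11Z)-α-zeacarotene 25 (not isolated)
Conditions: 17 (1.2 equiv), NaOMe, CH2Cl2/MeOH, 0 °C to rt, dark, Ar; then heptane, reflux, Ar; crystallisation
Reagents that add atoms: none
Why: Wittig olefination of the polyenyl ylide with the polyenal forms the last double bond and thermal Z-to-E isomerisation should give the all-E carotene, the ring stereocentre being too weakly acidic to be touched by NaOMe.

**Compound list**
1 | {[tert-butyl(dimethyl)silyl]oxy}acetaldehyde | O=CCO[Si](C)(C)C(C)(C)C | starting material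
2 | 3-(triphenyl-λ5-phosphanylidene)butan-2-one | CC(=O)C(C)=P(c1ccccc1)(c1ccccc1)c1ccccc1 | starting material
3 | (3E)-5-{[tert-butyl(dimethyl)silyl]oxy}-3-methylpent-3-en-2-one | CC(=O)/C(C)=C/CO[Si](C)(C)C(C)(C)C | intermediate
4 | tert-butyl(dimethyl){[(2E)-3-methyl-4-{[tri(propan-2-yl)silyl]oxy}penta-2,4-dien-1-yl]oxy}silane | C=C(O[Si](C(C)C)(C(C)C)C(C)C)/C(C)=C/CO[Si](C)(C)C(C)(C)C | intermediate
5 | 2-methylprop-2-enal (methacrolein) | CC(=C)C=O | starting material
6 | (1R,2S)-2-({[tert-butyl(dimethyl)silyl]oxy}methyl)-1,3-dimethyl-4-{[tri(propan-2-yl)silyl]oxy}cyclohex-3-ene-1-carbaldehyde | O=C[C@]1(C)CCC(O[Si](C(C)C)(C(C)C)C(C)C)=C(C)[C@@H]1CO[Si](C)(C)C(C)(C)C | intermediate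
7 | cesium (3S,4R)-3-({[tert-butyl(dimethyl)silyl]oxy}methyl)-4-formyl-2,4-dimethylcyclohex-1-en-1-olate | O=C[C@]1(C)CCC([O-])=C(C)[C@@H]1CO[Si](C)(C)C(C)(C)C.[Cs+] | intermediate
8 | (3S,4R)-3-({[tert-butyl(dimethyl)silyl]oxy}methyl)-4-formyl-2,4-dimethylcyclohex-1-en-1-yl trifluoromethanesulfonate | O=C[C@]1(C)CCC(OS(=O)(=O)C(F)(F)F)=C(C)[C@@H]1CO[Si](C)(C)C(C)(C)C | intermediate
9 | (1R,2S)-2-({[tert-butyl(dimethyl)silyl]oxy}methyl)-1,3-dimethylcyclohex-3-ene-1-carbaldehyde | O=C[C@]1(C)CCC=C(C)[C@@H]1CO[Si](C)(C)C(C)(C)C | intermediate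
10 | (E)-hydrazone of 9 | N/N=C/[C@]1(C)CCC=C(C)[C@@H]1CO[Si](C)(C)C(C)(C)C | intermediate
11 | [(1R)-2,6,6-trimethylcyclohex-2-en-1-yl]methanol ((R)-α-cyclogeraniol) | CC1=CCCC(C)(C)[C@H]1CO | intermediate
12 | (1R)-2,6,6-trimethylcyclohex-2-ene-1-carbaldehyde ((R)-α-cyclocitral) | CC1=CCCC(C)(C)[C@H]1C=O | intermediate
13 | ethyl (2E)-4-(diethoxyphosphoryl)-3-methylbut-2-enoate | CCOC(=O)/C=C(C)/CP(=O)(OCC)OCC | starting material
14 | lithium salt of the carbanion of 13 | CCOC(=O)/C=C(C)/[CH-]P(=O)(OCC)OCC.[Li+] | intermediate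
15 | ethyl (2E,4E)-3-methyl-5-[(1R)-2,6,6-trimethylcyclohex-2-en-1-yl]penta-2,4-dienoate | CCOC(=O)/C=C(C)/C=C/[C@H]1C(C)=CCCC1(C)C | intermediate
16 | (2E,4E)-3-methyl-5-[(1R)-2,6,6-trimethylcyclohex-2-en-1-yl]penta-2,4-dien-1-ol | OC/C=C(C)/C=C/[C@H]1C(C)=CCCC1(C)C | intermediate
17 | [(2E,4E)-3-methyl-5-[(1R)-2,6,6-trimethylcyclohex-2-en-1-yl]penta-2,4-dien-1-yl](triphenyl)phosphonium bromide | [Br-].c1ccccc1[P+](c1ccccc1)(c1ccccc1)C/C=C(C)/C=C/[C@H]1C(C)=CCCC1(C)C | intermediate
18 | (2E,6E)-1-bromo-3,7,11-trimethyldodeca-2,6,10-triene (farnesyl bromide) | CC(C)=CCC/C(C)=C/CC/C(C)=C/CBr | starting material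
19 | triphenyl[(2E,6E)-3,7,11-trimethyldodeca-2,6,10-trien-1-yl]phosphonium bromide | CC(C)=CCC/C(C)=C/CC/C(C)=C/C[P+](c1ccccc1)(c1ccccc1)c1ccccc1.[Br-] | intermediate
20 | (2E,4E,6E)-2,7-dimethylocta-2,4,6-trienedial | O=C/C(C)=C/C=C/C=C(C)/C=O | starting material
21 | triphenyl[(2E,6E)-3,7,11-trimethyldodeca-2,6,10-trien-1-ylidene]-λ5-phosphane (farnesyl ylide) | CC(C)=CCC/C(C)=C/CC/C(C)=C/C=P(c1ccccc1)(c1ccccc1)c1ccccc1 | intermediate
22 | (2E,4E,6E,8Z,10E,14E)-2,7,11,15,19-pentamethylicosa-2,4,6,8,10,14,18-heptaenal | CC(C)=CCC/C(C)=C/CC/C(C)=C/C=C\C(C)=C\C=C\C=C(C)\C=O | intermediate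
23 | (2E,4E,6E,8E,10E,14E)-2,7,11,15,19-pentamethylicosa-2,4,6,8,10,14,18-heptaenal | CC(C)=CCC/C(C)=C/CC/C(C)=C/C=C/C(C)=C/C=C/C=C(C)/C=O | intermediate
24 | [(2E,4E)-3-methyl-5-[(1R)-2,6,6-trimethylcyclohex-2-en-1-yl]penta-2,4-dien-1-ylidene](triphenyl)-λ5-phosphane (C15 ylide) | c1ccccc1P(=C/C=C(C)/C=C/[C@H]1C(C)=CCCC1(C)C)(c1ccccc1)c1ccccc1 | intermediate
25 | (11Z)-α-zeacarotene, (6R,11Z)-7′,8′-dihydro-ε,ψ-carotene | CC(C)=CCC/C(C)=C/CC/C(C)=C/C=C/C(C)=C/C=C/C=C(C)/C=C\C=C(C)\C=C\[C@H]1C(C)=CCCC1(C)C | intermediate
26 | α-zeacarotene, (6R)-7′,8′-dihydro-ε,ψ-carotene | CC(C)=CCC/C(C)=C/CC/C(C)=C/C=C/C(C)=C/C=C/C=C(C)/C=C/C=C(C)/C=C/[C@H]1C(C)=CCCC1(C)C | target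

**Step count**
Total: 13 steps. Longest linear sequence: 11 steps (steps 1 to 10, then step 13).

**Steps most likely to fail**

Step 3. What may go wrong: insufficient endo/exo or facial discrimination (the two diastereomers lead to opposite enantiomers of the ring), or protodesilylation of the diene by the acidic catalyst before cycloaddition. A reversed sense of induction alone would be met by the mirror-image catalyst. The fallback gives up catalyst control and resolves later. It sets out from diene 4 and methacrolein 5: cycloaddition promoted by catalytic Me2AlCl (CH2Cl2, −78 °C) should give the racemic adduct F1, of which both diastereomers are usable because the quaternary carbon later becomes symmetric. The unchanged operations of steps 4 to 6 then lead through the racemic cesium enolate F2, the racemic enol triflate F3, the racemic aldehyde F4 and its hydrazone F5 to racemic α-cyclogeraniol F6. Acylation with (1S)-camphanic chloride (pyridine, DMAP, CH2Cl2) and separation of the diastereomeric esters by crystallisation or chromatography should give the camphanate of the (R)-alcohol F7. Methanolysis (K2CO3, MeOH) comes back to the route at compound 11.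

Step 8. What may go wrong: deprotonation of the α-CH of aldehyde 12 by the phosphonate anion, with racemisation or shift of the ring double bond into conjugation. The fallback avoids any strong base at the aldehyde stage and builds the chain by another disconnection. It sets out from aldehyde 12: Wittig reaction with the neutral stabilised ylide 1-(triphenyl-λ5-phosphanylidene)propan-2-one (toluene, 90 °C) should give (R)-α-ionone F8. Addition of CH2=CHMgBr (THF, −20 °C) gives the tertiary vinyl carbinol F9 as a mixture of carbinol epimers, which does not matter. Treatment with Ph3P·HBr (MeOH, rt) with allylic transposition comes back to the route at phosphonium salt 17.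

Step 12. What may go wrong: a second olefination of the dialdehyde and E/Z scrambling through the delocalised allylic ylide, which waste the polyene and complicate purification. The fallback reverses the order in which the fragments are joined. It sets out from phosphonium salt 17 and dialdehyde 20: mono-condensation of the crystalline ring salt with excess 20 (NaOMe, CH2Cl2/MeOH; I2-catalysed equilibration) should give the ring-bearing C25 aldehyde F10. Farnesyl salt 19 is then used in excess on this mono-aldehyde (n-BuLi, THF, −78 °C to rt; then heptane, reflux), where double olefination cannot occur, and comes back to the route at the target 26.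

**Further compounds**
F1 | step 3 | racemic 2-({[tert-butyl(dimethyl)silyl]oxy}methyl)-1,3-dimethyl-4-{[tri(propan-2-yl)silyl]oxy}cyclohex-3-ene-1-carbaldehyde (both diastereomers) | O=CC1(C)CCC(O[Si](C(C)C)(C(C)C)C(C)C)=C(C)C1CO[Si](C)(C)C(C)(C)C
F2 | step 3 | racemic cesium 3-({[tert-butyl(dimethyl)silyl]oxy}methyl)-4-formyl-2,4-dimethylcyclohex-1-en-1-olate | O=CC1(C)CCC([O-])=C(C)C1CO[Si](C)(C)C(C)(C)C.[Cs+]
F3 | step 3 | racemic 3-({[tert-butyl(dimethyl)silyl]oxy}methyl)-4-formyl-2,4-dimethylcyclohex-1-en-1-yl trifluoromethanesulfonate | O=CC1(C)CCC(OS(=O)(=O)C(F)(F)F)=C(C)C1CO[Si](C)(C)C(C)(C)C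
F4 | step 3 | racemic 2-({[tert-butyl(dimethyl)silyl]oxy}methyl)-1,3-dimethylcyclohex-3-ene-1-carbaldehyde | O=CC1(C)CCC=C(C)C1CO[Si](C)(C)C(C)(C)C
F5 | step 3 | hydrazone of F4 | NN=CC1(C)CCC=C(C)C1CO[Si](C)(C)C(C)(C)C
F6 | step 3 | racemic (2,6,6-trimethylcyclohex-2-en-1-yl)methanol | CC1=CCCC(C)(C)C1CO
F7 | step 3 | [(1R)-2,6,6-trimethylcyclohex-2-en-1-yl]methyl (1S,4R)-4,7,7-trimethyl-3-oxo-2-oxabicyclo[2.2.1]heptane-1-carboxylate | CC1=CCCC(C)(C)[C@H]1COC(=O)[C@@]12CC[C@@](C)(C(=O)O1)C2(C)C
F8 | step 8 | (3E)-4-[(1R)-2,6,6-trimethylcyclohex-2-en-1-yl]but-3-en-2-one ((R)-α-ionone) | CC(=O)/C=C/[C@H]1C(C)=CCCC1(C)C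
F9 | step 8 | (1E)-3-methyl-1-[(1R)-2,6,6-trimethylcyclohex-2-en-1-yl]penta-1,4-dien-3-ol (both carbinol epimers) | C=CC(C)(O)/C=C/[C@H]1C(C)=CCCC1(C)C
F10 | step 12 | (2E,4E,6E,8E,10E,12E)-2,7,11-trimethyl-13-[(1R)-2,6,6-trimethylcyclohex-2-en-1-yl]trideca-2,4,6,8,10,12-hexaenal | O=C/C(C)=C/C=C/C=C(C)/C=C/C=C(C)/C=C/[C@H]1C(C)=CCCC1(C)C
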